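**Retrosynthetic overview**
- Target ⇒ triol lacking only the primary benzoate ⇒ bicyclic acetonide in which O7 and O2 are tied as a 1,3-dioxane (regioselective benzoylation, then acetal hydrolysis, in reverse).
- The cyclohexene is opened at C4=C5 by ring-closing metathesis ⇒ an acyclic 1,7-diene carried on the dioxane.
- Key C1–C6 bond: a dihydroxyacetone-type ketone (C1) plus a 3-(benzoyloxy)allyl indium nucleophile, in which the former carbonyl carbon of acrolein reacts with reversed polarity; this one step sets C1 and C6 and delivers the C6 benzoate.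
- The ketone comes from zinc fragmentation of a 6-iodo-D-fructofuranoside; C2 and C3 of the target are C3 and C4 of D-fructose.
- Ring order: furanose and 1,3-dioxane (step 1) → furanose opened (step 5) → cyclohexene by metathesis (step 6) → dioxane removed (step 7).

Assumption: target atoms are numbered C1 (quaternary carbinol), C2 (CH–OH), C3 (CH–OBz), C4=C5, C6 (CH–OBz), C7 (CH2OBz); the target is then (1S,2S,3R,6R), with O1, O2 and O6 on one face and O3 and C7 on the other. 3-Bromopropenyl benzoate is made (step 4), not bought.

**Step 1**
Reactants: 1 D-fructose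
Product: 3 methyl 1,3-O-isopropylidene-α-D-fructofuranoside, via methyl α-D-fructofuranoside 2 (not isolated)
Conditions: MeOH, AcCl (cat.), 25 °C, 1 h; Et3N, evaporate; then Me2C(OMe)2, acetone, TsOH (cat.), 25 °C
Reagents that add atoms: methanol, CO; 2,2-dimethoxypropane, COC(C)(C)OC
Why: Kinetic Fischer glycosidation gives the methyl furanosides, and in the acid-catalysed transacetalisation that follows only the α-anomer has C1 cis to O3 and can close the cis-fused 1,3-dioxane, so the anomers drain into 3; C3 and C4 of fructose (later C2 and C3) are carried through untouched and no lasting stereocentre is made.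

**Step 2**
Reactants: 3 methyl 1,3-O-isopropylidene-α-D-fructofuranoside
Product: 4 methyl 6-deoxy-6-iodo-1,3-O-isopropylidene-α-D-fructofuranoside
Conditions: PPh3, I2, imidazole, THF, 0 → 25 °C
Reagents that add atoms: iodine, [I][I]
Why: Appel-type iodination (Garegg–Samuelsson conditions) displaces the phosphonium-activated primary 6-OH by SN2 much faster than the secondary 4-OH, and imidazole keeps the medium non-acidic for the ketoside and acetonide; no stereocentre is touched.

**Step 3**
Reactants: 4 methyl 6-deoxy-6-iodo-1,3-O-isopropylidene-α-D-fructofuranoside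
Product: 5 methyl 4-O-benzoyl-6-deoxy-6-iodo-1,3-O-isopropylidene-α-D-fructofuranoside
Conditions: BzCl, Et3N, DMAP (cat.), CH2Cl2, 0 °C
Reagents that add atoms: benzoyl chloride, O=C(Cl)c1ccccc1
Why: DMAP-catalysed O-acylation of the only free hydroxyl (O4, the later C3 benzoate); no stereocentre is touched.

**Step 4**
Reactants: 6 acrolein; 7 benzoyl bromide
Product: 8 3-bromoprop-1-enyl benzoate (E/Z mixture)
Conditions: ZnCl2 (cat.), CH2Cl2, −20 → 0 °C
Reagents that add atoms: none
Why: ZnCl2-catalysed addition of the acyl bromide across the enal (1,2-addition, then allylic transposition of bromide to the conjugated enol ester) is the known preparation of 3-bromopropenyl esters and turns the electrophilic carbonyl carbon of acrolein into the oxygen-bearing end of an allyl bromide; no stereocentre, and both alkene isomers are used.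

**Step 5**
Reactants: 5 methyl 4-O-benzoyl-6-deoxy-6-iodo-1,3-O-isopropylidene-α-D-fructofuranoside; 8 3-bromoprop-1-enyl benzoate
Product: 11 (1R)-1-[(4S,5R)-5-[(1R)-1-(benzoyloxy)prop-2-enyl]-5-hydroxy-2,2-dimethyl-1,3-dioxan-4-yl]prop-2-enyl benzoate, via dioxanone ketone 9 (not isolated), via benzoyloxyallylindium dibromide 10 (not isolated)
Conditions: Zn dust, THF/H2O (4:1), ultrasound, 40 °C; then 8 (3 equiv), In powder (2 equiv), 25 °C
Reagents that add atoms: none
Why: Proposed new method: Bernet–Vasella zinc insertion into the carbon–iodine bond and β-elimination of the ring oxygen (known for iodo-aldofuranosides, here on a ketofuranoside) unmask the base-sensitive dioxanone 9, which is trapped at once by organoindium 10 in a Barbier-type α-hydroxyallylation (known for aldehydes, here on an activated α,α'-dialkoxy ketone), the oxygen-bearing allyl terminus bonding to the ketone carbon through a six-membered cyclic transition state; equatorial attack on the chair 1,3-dioxan-5-one, anti to both ring C–O bonds and trans to the equatorial C4 side chain, sets C1 with its hydroxyl cis to O2, and in that transition state the sector next to the side chain is taken by hydrogen or by the slim allyl arm and not by the benzoate, which gives the 6R centre with O6 cis to O1.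

**Step 6**
Reactants: 11 the diene carbinol from step 5
Product: 12 (4aR,5R,8R,8aS)-4a-hydroxy-2,2-dimethyl-4a,5,8,8a-tetrahydro-4H-1,3-benzodioxine-5,8-diyl dibenzoate (trans ring fusion)
Conditions: second-generation Grubbs catalyst RuCl2(=CHPh)(PCy3)(H2IMes) (5 mol%), CH2Cl2 (0.01 M), 40 °C
Reagents that add atoms: none
Why: Ring-closing olefin metathesis of a 1,7-diene whose two vinyl-bearing arms sit gauche (both equatorial) on the dioxane chair closes the cyclohexene with loss of ethene; the free tertiary alcohol and the benzoates are tolerated and no stereocentre is touched.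

**Step 7**
Reactants: 12 the bicyclic acetonide
Product: 13 (1S,2S,3R,6R)-1,2-dihydroxy-1-(hydroxymethyl)cyclohex-4-ene-3,6-diyl dibenzoate
Conditions: AcOH/H2O (4:1), 50 °C
Reagents that add atoms: none
Why: Acid-catalysed acetal hydrolysis frees O2 and O7; aqueous acetic acid is too mild to ionise the allylic benzoates or to drive acyl migration, and no stereocentre is touched.

**Step 8**
Reactants: 13 the triol
Product: 14 (1S,2S,3R,6R)-1-[(benzoyloxy)methyl]-1,2-dihydroxycyclohex-4-ene-3,6-diyl dibenzoate (target)
Conditions: BzCl (1.1 equiv), pyridine, CH2Cl2, −40 → 0 °C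
Reagents that add atoms: benzoyl chloride, O=C(Cl)c1ccccc1
Why: Regioselective O-acylation: the primary C7 hydroxyl is far more accessible than the secondary C2 hydroxyl (flanked by quaternary C1 and benzoylated C3) and the tertiary C1 hydroxyl, so one equivalent of acid chloride at low temperature gives the primary benzoate; no stereocentre is touched.

**Compound list**
1 | D-fructose | OC[C@H]([C@H]([C@@H](C(=O)CO)O)O)O | starting material
2 | methyl α-D-fructofuranoside (formed alongside its β-anomer) | CO[C@@]1(CO)O[C@H](CO)[C@@H](O)[C@@H]1O | intermediate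
3 | methyl 1,3-O-isopropylidene-α-D-fructofuranoside | CO[C@]12COC(C)(C)O[C@H]1[C@H](O)[C@@H](CO)O2 | intermediate
4 | methyl 6-deoxy-6-iodo-1,3-O-isopropylidene-α-D-fructofuranoside | CO[C@]12COC(C)(C)O[C@H]1[C@H](O)[C@@H](CI)O2 | intermediate
5 | methyl 4-O-benzoyl-6-deoxy-6-iodo-1,3-O-isopropylidene-α-D-fructofuranoside | CO[C@]12COC(C)(C)O[C@H]1[C@H](OC(=O)c3ccccc3)[C@@H](CI)O2 | intermediate
6 | acrolein | C=CC=O | starting material
7 | benzoyl bromide | O=C(Br)c1ccccc1 | starting material
8 | 3-bromoprop-1-enyl benzoate (E/Z mixture) | BrCC=COC(=O)c1ccccc1 | intermediate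
9 | (1R)-1-[(4S)-2,2-dimethyl-5-oxo-1,3-dioxan-4-yl]prop-2-enyl benzoate | O=C1COC(C)(C)O[C@H]1[C@H](OC(=O)c2ccccc2)C=C | intermediate
10 | (Z)-3-(benzoyloxy)prop-2-enylindium dibromide (trivalent indium; one component of the organoindium mixture) | O=C(O/C=C\C[In](Br)Br)c1ccccc1 | intermediate
11 | (1R)-1-[(4S,5R)-5-[(1R)-1-(benzoyloxy)prop-2-enyl]-5-hydroxy-2,2-dimethyl-1,3-dioxan-4-yl]prop-2-enyl benzoate | C=C[C@@H](OC(=O)c1ccccc1)[C@]2(O)COC(C)(C)O[C@H]2[C@H](OC(=O)c1ccccc1)C=C | intermediate
12 | (4aR,5R,8R,8aS)-4a-hydroxy-2,2-dimethyl-4a,5,8,8a-tetrahydro-4H-1,3-benzodioxine-5,8-diyl dibenzoate | CC1(C)OC[C@@]2(O)[C@H](OC(=O)c3ccccc3)C=C[C@@H](OC(=O)c3ccccc3)[C@@H]2O1 | intermediate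
13 | (1S,2S,3R,6R)-1,2-dihydroxy-1-(hydroxymethyl)cyclohex-4-ene-3,6-diyl dibenzoate | OC[C@@]1(O)[C@H](OC(=O)c2ccccc2)C=C[C@@H](OC(=O)c2ccccc2)[C@@H]1O | intermediate
14 | (1S,2S,3R,6R)-1-[(benzoyloxy)methyl]-1,2-dihydroxycyclohex-4-ene-3,6-diyl dibenzoate | O=C(OC[C@@]1(O)[C@H](OC(=O)c2ccccc2)C=C[C@@H](OC(=O)c2ccccc2)[C@@H]1O)c1ccccc1 | target

**Step count**
Total steps: 8. Longest linear sequence: 7 (steps 1, 2, 3, 5, 6, 7, 8 from D-fructose); step 4 is a one-step side branch.

**Steps most likely to fail, with fallbacks**

Step 5 (highest risk). The ketone acceptor is unprecedented for this reagent, ketone 9 can lose benzoate by β-elimination if it lingers, and the C6 selectivity may be modest; the 6-epimer would have to be removed by chromatography at 11 or 12. The fallback sets out from 5 and comes back at 12, and replaces the one-step hydroxyallylation by an acyl-anion addition followed by a stereocontrolled reduction.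
- The zinc fragmentation of 5 is run alone and ketone 9 is isolated by a cold neutral work-up.
- The acryloyl anion equivalent 1-lithio-1-methoxyallene F1 (methoxyallene, nBuLi, THF, −78 °C) adds to 9 along the same equatorial trajectory to give the allenyl carbinol F2.
- Brief aqueous oxalic acid (THF/H2O, 0 °C) hydrolyses the enol ether to the α-hydroxy vinyl ketone F3.
- Metathesis with RuCl2(=CHPh)(PCy3)(H2IMes) closes the bicyclic enone F4.
- Luche reduction (NaBH4, CeCl3·7H2O, MeOH, −78 °C) delivers hydride axially, anti to the axial C1–O bond, and gives the allylic alcohol F5 with O6 cis to O1.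
- BzCl, pyridine and DMAP acylate the secondary hydroxyl of F5 and give 12.

Step 8. Over-benzoylation at O2, or base-induced benzoate migration, would erode the yield. The fallback sets out from 13 and comes back at 14. It replaces reagent-controlled chemical acylation by enzyme-catalysed transesterification (immobilised Candida antarctica lipase B, vinyl benzoate, THF, 40 °C), in which access to the active-site serine, not intrinsic nucleophilicity, selects the primary hydroxyl under neutral conditions. No new compound is made (F0).

Step 6. Both alkenes carry allylic benzoates and the new ring must fuse trans onto the dioxane, so closure may be slow. The fallback sets out from 11 and comes back at 13, and reverses the order of deprotection and cyclisation. The acetonide of 11 is hydrolysed first (AcOH/H2O, 50 °C) to the acyclic triol diene F6, which is then closed with the same ruthenium catalyst, free of the ring-fusion constraint, to give 13 directly.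

**Further compounds**
F1 | step 5 | 1-lithio-1-methoxyallene | [Li]C(OC)=C=C
F2 | step 5 | (1R)-1-[(4S,5S)-5-hydroxy-5-(1-methoxypropa-1,2-dienyl)-2,2-dimethyl-1,3-dioxan-4-yl]prop-2-enyl benzoate | C=C=C(OC)[C@]1(O)COC(C)(C)O[C@H]1[C@H](OC(=O)c2ccccc2)C=C
F3 | step 5 | (1R)-1-[(4S,5S)-5-acryloyl-5-hydroxy-2,2-dimethyl-1,3-dioxan-4-yl]prop-2-enyl benzoate | C=CC(=O)[C@]1(O)COC(C)(C)O[C@H]1[C@H](OC(=O)c2ccccc2)C=C
F4 | step 5 | bicyclic enone: the 6-oxo analogue of 12 lacking the C6 benzoate (target numbering) | CC1(C)OC[C@@]2(O)C(=O)C=C[C@@H](OC(=O)c3ccccc3)[C@@H]2O1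
F5 | step 5 | allylic alcohol: 12 with free C6 hydroxyl (target numbering) | CC1(C)OC[C@@]2(O)[C@H](O)C=C[C@@H](OC(=O)c3ccccc3)[C@@H]2O1
F6 | step 6 | acyclic triol diene: 11 without the isopropylidene group | C=C[C@@H](OC(=O)c1ccccc1)[C@](O)(CO)[C@@H](O)[C@H](OC(=O)c1ccccc1)C=C
F0 | step 8 | none | none
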